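**Plan**

1. Cuts (retrosynthesis): the two quinone C=O groups go back to a 2,3,6-trisubstituted phenol whose para C–H is oxidised last. The chain is then cut at the CH2–CH= bond between C1 and C2 of prenyl unit 5 (units counted from the ring, each C1H2–C2H=C3(CH3)–C4H2). Further cuts are aryl–C1 of unit 1, C4 of unit 4–C1 of unit 5, the CH2–CH= bond of unit 6 and the bond to C1 of unit 7.
2. Forward, ring half: 2-methoxy-5-methylphenol is brominated ortho, MOM-protected and allylated with geranylgeranyl bromide. SeO2 hydroxylates the terminal E-methyl, and CH2CO2H (from acetic acid) is attached there to give acid 11 (benzene ring, units 1–4, C1 of unit 5, plus a carboxyl that is lost).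
3. Forward, tail half: a second geranylgeranyl bromide is extended at its head by propargylation, methylalumination/iodination, butynylzinc coupling and a second methylalumination/iodination to the C29 iodide 23 (C2–C4 of unit 5, units 6–10).
4. Union and end: acid and iodide are joined by nickel-electrocatalytic decarboxylative alkenylation; MOM removal and Co(salen)/O2 oxidation of the phenol give the quinone.
5. Enabling feature: C1 of unit 5 is a primary carbon held one CH2 (C4 of unit 4) away from the C2=C3 olefin of unit 4, so it can be a non-allylic radical released from a 4-methylalk-4-enoic acid. C2 of unit 5 is the CH end of a trisubstituted olefin that can be preset as an (E)-2-methylalkenyl iodide. The benzene ring is inert at the cathode as a MOM-protected methoxyphenol with its para CH free.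
6. Stereochemistry: there are no stereocentres. The E olefins of units 1–3 and 7–9 come from two molecules of (2E,6E,10E)-geranylgeraniol, that of unit 4 from the E-selective SeO2 oxidation, and those of units 5 and 6 from syn-methylalumination of terminal alkynes; all are carried through with retention.

Key step: step 12

Assumption: (2E,6E,10E)-geranylgeraniol, 2-methoxy-5-methylphenol, trimethyl(prop-1-ynyl)silane and (4-bromobut-1-ynyl)trimethylsilane are taken as purchasable, the first as the single all-E isomer.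

**Route**

Step 1
Reactants: 1 2-methoxy-5-methylphenol
Product: 2 2-bromo-6-methoxy-3-methylphenol
Conditions: NBS (1.0 equiv), i-Pr2NH (0.1 equiv), CH2Cl2, 0 °C → rt
Reagents that add atoms: N-bromosuccinimide, O=C1CCC(=O)N1Br
Why: Amine-mediated ortho-selective electrophilic bromination of a phenol (the N-bromoamine is delivered through hydrogen bonding to the OH) should place bromine on the only free ortho carbon, between OH and CH3, and leave the para C–H untouched.

Step 2
Reactants: 2 2-bromo-6-methoxy-3-methylphenol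
Product: 3 2-bromo-4-methoxy-3-(methoxymethoxy)-1-methylbenzene
Conditions: NaH, MOMCl, THF/DMF, 0 °C → rt
Reagents that add atoms: chloromethyl methyl ether, COCCl
Why: O-Alkylation of the sodium phenoxide (Williamson type) should give the MOM ether, which removes the acidic proton, stabilises the later ortho-metalated arene by chelation and keeps the para C–H for the final oxidation.

Step 3
Reactants: 4 (2E,6E,10E)-geranylgeraniol
Product: 5 (2E,6E,10E)-geranylgeranyl bromide
Conditions: PBr3 (0.4 equiv), pyridine (cat.), Et2O, −10 → 0 °C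
Reagents that add atoms: phosphorus tribromide, BrP(Br)Br
Why: Bromination of a primary allylic alcohol with PBr3 at low temperature proceeds by SN2 at CH2 without allylic transposition, so the three E olefins should be retained.

Step 4
Reactants: 3 2-bromo-4-methoxy-3-(methoxymethoxy)-1-methylbenzene; 5 (2E,6E,10E)-geranylgeranyl bromide
Product: 8 1-methoxy-2-(methoxymethoxy)-4-methyl-3-[(2E,6E,10E)-3,7,11,15-tetramethylhexadeca-2,6,10,14-tetraenyl]benzene, via aryllithium 6 (not isolated), via arylcopper 7 (not isolated)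
Conditions: n-BuLi, THF, −78 °C; CuBr·SMe2 (1.0 equiv), −78 → −40 °C; then 5, −78 → 0 °C
Reagents that add atoms: none
Why: Bromine–lithium exchange, transmetalation to monovalent copper and allylic substitution at the unhindered primary carbon of the γ,γ-disubstituted allyl bromide (SN2 mode) should form the aryl–CH2 bond with the 2E geometry intact.

Step 5
Reactants: 8 1-methoxy-2-(methoxymethoxy)-4-methyl-3-[(2E,6E,10E)-3,7,11,15-tetramethylhexadeca-2,6,10,14-tetraenyl]benzene
Product: 9 (2E,6E,10E,14E)-16-[3-methoxy-2-(methoxymethoxy)-6-methylphenyl]-2,6,10,14-tetramethylhexadeca-2,6,10,14-tetraen-1-ol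
Conditions: SeO2 (0.3 equiv), t-BuOOH (3 equiv), salicylic acid (0.1 equiv), CH2Cl2, 0 °C → rt
Reagents that add atoms: selenium dioxide (catalytic oxygen carrier), O=[Se]=O; tert-butyl hydroperoxide, CC(C)(C)OO
Why: Riley-type catalytic allylic oxidation (ene reaction, then [2,3]-sigmatropic shift) should attack the terminal isopropylidene group, the most accessible and electron-rich olefin, and hydroxylate its E-methyl group, which fixes the E geometry of the future unit-4 olefin.

Step 6
Reactants: 9 (2E,6E,10E,14E)-16-[3-methoxy-2-(methoxymethoxy)-6-methylphenyl]-2,6,10,14-tetramethylhexadeca-2,6,10,14-tetraen-1-ol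
Product: 10 3-[(2E,6E,10E,14E)-16-bromo-3,7,11,15-tetramethylhexadeca-2,6,10,14-tetraenyl]-1-methoxy-2-(methoxymethoxy)-4-methylbenzene
Conditions: CBr4, PPh3, 2,6-lutidine, CH2Cl2, 0 °C
Reagents that add atoms: carbon tetrabromide, BrC(Br)(Br)Br
Why: Appel bromination under buffered neutral conditions should replace the primary allylic hydroxyl by bromide without touching the MOM ether or the olefin geometry.

Step 7
Reactants: 10 3-[(2E,6E,10E,14E)-16-bromo-3,7,11,15-tetramethylhexadeca-2,6,10,14-tetraenyl]-1-methoxy-2-(methoxymethoxy)-4-methylbenzene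
Product: 11 (4E,8E,12E,16E)-18-[3-methoxy-2-(methoxymethoxy)-6-methylphenyl]-4,8,12,16-tetramethyloctadeca-4,8,12,16-tetraenoic acid
Conditions: AcOH (3 equiv), LDA (6 equiv), THF/DMPU, 0 → 40 °C; then 10, 0 °C → rt; aq. NaH2PO4
Reagents that add atoms: acetic acid, CC(=O)O
Why: SN2 alkylation of the acetic acid dianion at the primary allylic bromide should add CH2–CO2H, whose CH2 is the future C1 of unit 5 and whose carboxyl is the traceless radical precursor.

Step 8
Reactants: 5 (2E,6E,10E)-geranylgeranyl bromide; 12 trimethyl(prop-1-ynyl)silane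
Product: 15 (5E,9E,13E)-6,10,14,18-tetramethylnonadeca-5,9,13,17-tetraen-1-yne, via lithiated silylpropyne 13 (not isolated), via silylated enyne 14 (not isolated)
Conditions: 12, n-BuLi, THF, −78 °C; then 5, −78 °C → rt; then MeOH, K2CO3 (cat.), rt
Reagents that add atoms: none
Why: The lithiated silylpropyne should be alkylated at its propargylic carbon by the primary allylic bromide (SN2, E retained), and methanolysis of the C–Si bond then frees the terminal alkyne.

Step 9
Reactants: 15 (5E,9E,13E)-6,10,14,18-tetramethylnonadeca-5,9,13,17-tetraen-1-yne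
Product: 17 (1E,5E,9E,13E)-1-iodo-2,6,10,14,18-pentamethylnonadeca-1,5,9,13,17-pentaene, via alkenylalane 16 (not isolated)
Conditions: Me3Al (2 equiv), Cp2ZrCl2 (0.25 equiv), CH2Cl2, 0 °C → rt; then I2, THF, −30 → 0 °C
Reagents that add atoms: trimethylaluminium, C[Al](C)C; iodine, II
Why: Negishi zirconium-catalysed carboalumination adds CH3 and Al syn across the terminal alkyne with Al on the terminal carbon, and iodinolysis with retention should give the (E)-2-methylalkenyl iodide, which sets the unit-6 olefin geometry.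

Step 10
Reactants: 17 (1E,5E,9E,13E)-1-iodo-2,6,10,14,18-pentamethylnonadeca-1,5,9,13,17-pentaene; 18 (4-bromobut-1-ynyl)trimethylsilane
Product: 21 (5E,9E,13E,17E)-6,10,14,18,22-pentamethyltricosa-5,9,13,17,21-pentaen-1-yne, via alkylzinc bromide 19 (not isolated), via silylated enyne 20 (not isolated)
Conditions: 18, Zn dust, LiCl, THF, 50 °C; then 17, PdCl2(dppf) (3 mol%), THF, rt; then MeOH, K2CO3 (cat.), rt
Reagents that add atoms: none
Why: Negishi coupling of the homopropargylic zinc reagent with the alkenyl iodide under zerovalent palladium catalysis should form the CH2–CH= bond of unit 6 with retention of the E geometry, and methanolysis removes the silyl cap.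

Step 11
Reactants: 21 (5E,9E,13E,17E)-6,10,14,18,22-pentamethyltricosa-5,9,13,17,21-pentaen-1-yne
Product: 23 (1E,5E,9E,13E,17E)-1-iodo-2,6,10,14,18,22-hexamethyltricosa-1,5,9,13,17,21-hexaene, via alkenylalane 22 (not isolated)
Conditions: Me3Al (2 equiv), Cp2ZrCl2 (0.25 equiv), CH2Cl2, 0 °C → rt; then I2, THF, −30 → 0 °C
Reagents that add atoms: trimethylaluminium, C[Al](C)C; iodine, II
Why: A second syn-methylalumination/iodinolysis, with Al on the terminal carbon, should set the E geometry of the unit-5 olefin and install the iodide needed for the fragment union.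

Step 12
Reactants: 11 (4E,8E,12E,16E)-18-[3-methoxy-2-(methoxymethoxy)-6-methylphenyl]-4,8,12,16-tetramethyloctadeca-4,8,12,16-tetraenoic acid; 23 (1E,5E,9E,13E,17E)-1-iodo-2,6,10,14,18,22-hexamethyltricosa-1,5,9,13,17,21-hexaene
Product: 25 1-methoxy-2-(methoxymethoxy)-4-methyl-3-[(2E,6E,10E,14E,18E,22E,26E,30E,34E)-3,7,11,15,19,23,27,31,35,39-decamethyltetraconta-2,6,10,14,18,22,26,30,34,38-decaenyl]benzene, via N-acyloxyphthalimide 24 (not isolated)
Conditions: N-hydroxyphthalimide, N,N′-diisopropylcarbodiimide, DMF/THF, rt; then 23, NiCl2·6H2O (10 mol%), 2,2′-bipyridine (10 mol%), AgNO3 (0.3 equiv), LiCl, Mg anode/RVC cathode, undivided cell, constant current (about 2.5 F/mol), rt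
Reagents that add atoms: none
Why: The acid is activated in the flask as the redox-active ester 24; at the silver-coated cathode the divalent nickel/bipyridine precatalyst is reduced to low-valent nickel, which adds oxidatively to the C–I bond of 23 with retention of the E geometry, while single-electron reduction of 24 expels phthalimide anion and CO2 and leaves the primary radical at C1 of unit 5. Capture of this radical by the alkenylnickel species and reductive elimination from trivalent nickel form the CH2–CH= bond, the magnesium anode supplying the electrons. The closest known reaction type is the nickel-electrocatalytic decarboxylative alkenylation of redox-active esters with alkenyl halides, which is established for joining 4-methylalk-4-enoic acid units to (E)-2-methylalkenyl iodides in polyprenoid chains. No ring is closed and no stereocentre is formed; the E geometry at C2=C3 of unit 5 is carried over from the iodide and the other eight olefins are spectators. The step needs cross-coupling to win over radical dimerisation, hydrodeiodination and iodide homocoupling, which the slow electrolytic release of the radical next to a standing pool of alkenylnickel should secure. It also needs the radical not to cyclise: the unit-4 olefin is reachable only by a reversible 3-exo closure and the next olefin only by a slow seven-membered closure, and the MOM ether keeps both an acidic O–H and a reducible quinone away from the cathode.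

Step 13
Reactants: 25 1-methoxy-2-(methoxymethoxy)-4-methyl-3-[(all-E)-decaprenyl]benzene
Product: 27 2-methoxy-5-methyl-6-[(2E,6E,10E,14E,18E,22E,26E,30E,34E)-3,7,11,15,19,23,27,31,35,39-decamethyltetraconta-2,6,10,14,18,22,26,30,34,38-decaenyl]phenol, via aryl silyl ether 26 (not isolated)
Conditions: TMSOTf, 2,2′-bipyridyl, CH2Cl2, 0 °C → rt; then H2O
Reagents that add atoms: none
Why: TMSOTf/2,2′-bipyridyl cleaves aromatic MOM ethers through the aryl silyl ether under buffered, non-protic conditions, so the ortho-prenyl phenol should be released without acid-induced chroman formation or olefin isomerisation.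

Step 14
Reactants: 27 2-methoxy-5-methyl-6-[(all-E)-decaprenyl]phenol
Product: 28 2-methoxy-5-methyl-6-[(2E,6E,10E,14E,18E,22E,26E,30E,34E)-3,7,11,15,19,23,27,31,35,39-decamethyltetraconta-2,6,10,14,18,22,26,30,34,38-decaenyl]cyclohexa-2,5-diene-1,4-dione
Conditions: Co(salen) (10 mol%), O2 (1 atm), DMF/CH2Cl2, rt
Reagents that add atoms: dioxygen, O=O
Why: Co(salen)-catalysed aerobic oxidation of a 2,3,6-trisubstituted phenol with a free para position proceeds through the phenoxyl radical and oxygenation at the para carbon, which should give the p-benzoquinone with the second carbonyl at the only unsubstituted carbon para to OH.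

**Compound list**

1 | 2-methoxy-5-methylphenol | COc1ccc(C)cc1O | starting material
2 | 2-bromo-6-methoxy-3-methylphenol | COc1ccc(C)c(Br)c1O | intermediate
3 | 2-bromo-4-methoxy-3-(methoxymethoxy)-1-methylbenzene | COCOc1c(OC)ccc(C)c1Br | intermediate
4 | (2E,6E,10E)-geranylgeraniol, (2E,6E,10E)-3,7,11,15-tetramethylhexadeca-2,6,10,14-tetraen-1-ol | OC/C=C(\C)CC/C=C(\C)CC/C=C(\C)CCC=C(C)C | starting material
5 | (2E,6E,10E)-geranylgeranyl bromide | BrC/C=C(\C)CC/C=C(\C)CC/C=C(\C)CCC=C(C)C | intermediate
6 | [3-methoxy-2-(methoxymethoxy)-6-methylphenyl]lithium (formed in the flask) | COCOc1c(OC)ccc(C)c1[Li] | intermediate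
7 | [3-methoxy-2-(methoxymethoxy)-6-methylphenyl]copper (formed in the flask) | COCOc1c(OC)ccc(C)c1[Cu] | intermediate
8 | 1-methoxy-2-(methoxymethoxy)-4-methyl-3-[(2E,6E,10E)-3,7,11,15-tetramethylhexadeca-2,6,10,14-tetraenyl]benzene | COCOc1c(OC)ccc(C)c1C/C=C(\C)CC/C=C(\C)CC/C=C(\C)CCC=C(C)C | intermediate
9 | (2E,6E,10E,14E)-16-[3-methoxy-2-(methoxymethoxy)-6-methylphenyl]-2,6,10,14-tetramethylhexadeca-2,6,10,14-tetraen-1-ol | COCOc1c(OC)ccc(C)c1C/C=C(\C)CC/C=C(\C)CC/C=C(\C)CC/C=C(\C)CO | intermediate
10 | 3-[(2E,6E,10E,14E)-16-bromo-3,7,11,15-tetramethylhexadeca-2,6,10,14-tetraenyl]-1-methoxy-2-(methoxymethoxy)-4-methylbenzene | COCOc1c(OC)ccc(C)c1C/C=C(\C)CC/C=C(\C)CC/C=C(\C)CC/C=C(\C)CBr | intermediate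
11 | (4E,8E,12E,16E)-18-[3-methoxy-2-(methoxymethoxy)-6-methylphenyl]-4,8,12,16-tetramethyloctadeca-4,8,12,16-tetraenoic acid | COCOc1c(OC)ccc(C)c1C/C=C(\C)CC/C=C(\C)CC/C=C(\C)CC/C=C(\C)CCC(=O)O | intermediate
12 | trimethyl(prop-1-ynyl)silane | CC#C[Si](C)(C)C | starting material
13 | [3-(trimethylsilyl)prop-2-ynyl]lithium (formed in the flask) | [Li]CC#C[Si](C)(C)C | intermediate
14 | trimethyl[(5E,9E,13E)-6,10,14,18-tetramethylnonadeca-5,9,13,17-tetraen-1-ynyl]silane (formed in the flask) | C[Si](C)(C)C#CCC/C=C(\C)CC/C=C(\C)CC/C=C(\C)CCC=C(C)C | intermediate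
15 | (5E,9E,13E)-6,10,14,18-tetramethylnonadeca-5,9,13,17-tetraen-1-yne | C#CCC/C=C(\C)CC/C=C(\C)CC/C=C(\C)CCC=C(C)C | intermediate
16 | dimethyl[(1E,5E,9E,13E)-2,6,10,14,18-pentamethylnonadeca-1,5,9,13,17-pentaenyl]alane (formed in the flask) | C[Al](C)/C=C(\C)CC/C=C(\C)CC/C=C(\C)CC/C=C(\C)CCC=C(C)C | intermediate
17 | (1E,5E,9E,13E)-1-iodo-2,6,10,14,18-pentamethylnonadeca-1,5,9,13,17-pentaene | I/C=C(\C)CC/C=C(\C)CC/C=C(\C)CC/C=C(\C)CCC=C(C)C | intermediate
18 | (4-bromobut-1-ynyl)trimethylsilane | C[Si](C)(C)C#CCCBr | starting material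
19 | [4-(trimethylsilyl)but-3-ynyl]zinc bromide (formed in the flask) | C[Si](C)(C)C#CCC[Zn]Br | intermediate
20 | trimethyl[(5E,9E,13E,17E)-6,10,14,18,22-pentamethyltricosa-5,9,13,17,21-pentaen-1-ynyl]silane (formed in the flask) | C[Si](C)(C)C#CCC/C=C(\C)CC/C=C(\C)CC/C=C(\C)CC/C=C(\C)CCC=C(C)C | intermediate
21 | (5E,9E,13E,17E)-6,10,14,18,22-pentamethyltricosa-5,9,13,17,21-pentaen-1-yne | C#CCC/C=C(\C)CC/C=C(\C)CC/C=C(\C)CC/C=C(\C)CCC=C(C)C | intermediate
22 | dimethyl[(1E,5E,9E,13E,17E)-2,6,10,14,18,22-hexamethyltricosa-1,5,9,13,17,21-hexaenyl]alane (formed in the flask) | C[Al](C)/C=C(\C)CC/C=C(\C)CC/C=C(\C)CC/C=C(\C)CC/C=C(\C)CCC=C(C)C | intermediate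
23 | (1E,5E,9E,13E,17E)-1-iodo-2,6,10,14,18,22-hexamethyltricosa-1,5,9,13,17,21-hexaene | I/C=C(\C)CC/C=C(\C)CC/C=C(\C)CC/C=C(\C)CC/C=C(\C)CCC=C(C)C | intermediate
24 | 1,3-dioxoisoindolin-2-yl (4E,8E,12E,16E)-18-[3-methoxy-2-(methoxymethoxy)-6-methylphenyl]-4,8,12,16-tetramethyloctadeca-4,8,12,16-tetraenoate (formed in the flask) | COCOc1c(OC)ccc(C)c1C/C=C(\C)CC/C=C(\C)CC/C=C(\C)CC/C=C(\C)CCC(=O)ON1C(=O)c2ccccc2C1=O | intermediate
25 | 1-methoxy-2-(methoxymethoxy)-4-methyl-3-[(2E,6E,10E,14E,18E,22E,26E,30E,34E)-3,7,11,15,19,23,27,31,35,39-decamethyltetraconta-2,6,10,14,18,22,26,30,34,38-decaenyl]benzene | COCOc1c(OC)ccc(C)c1C/C=C(\C)CC/C=C(\C)CC/C=C(\C)CC/C=C(\C)CC/C=C(\C)CC/C=C(\C)CC/C=C(\C)CC/C=C(\C)CC/C=C(\C)CCC=C(C)C | intermediate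
26 | trimethyl{6-methoxy-3-methyl-2-[(all-E)-decaprenyl]phenoxy}silane (formed in the flask) | C[Si](C)(C)Oc1c(OC)ccc(C)c1C/C=C(\C)CC/C=C(\C)CC/C=C(\C)CC/C=C(\C)CC/C=C(\C)CC/C=C(\C)CC/C=C(\C)CC/C=C(\C)CC/C=C(\C)CCC=C(C)C | intermediate
27 | 2-methoxy-5-methyl-6-[(2E,6E,10E,14E,18E,22E,26E,30E,34E)-3,7,11,15,19,23,27,31,35,39-decamethyltetraconta-2,6,10,14,18,22,26,30,34,38-decaenyl]phenol | COc1ccc(C)c(C/C=C(\C)CC/C=C(\C)CC/C=C(\C)CC/C=C(\C)CC/C=C(\C)CC/C=C(\C)CC/C=C(\C)CC/C=C(\C)CC/C=C(\C)CCC=C(C)C)c1O | intermediate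
28 | 2-methoxy-5-methyl-6-[(2E,6E,10E,14E,18E,22E,26E,30E,34E)-3,7,11,15,19,23,27,31,35,39-decamethyltetraconta-2,6,10,14,18,22,26,30,34,38-decaenyl]cyclohexa-2,5-diene-1,4-dione (CID25010748) | COC1=CC(=O)C(C)=C(C/C=C(\C)CC/C=C(\C)CC/C=C(\C)CC/C=C(\C)CC/C=C(\C)CC/C=C(\C)CC/C=C(\C)CC/C=C(\C)CC/C=C(\C)CCC=C(C)C)C1=O | target

**Step count and risks**

Total step count: 14. Longest linear sequence: 9 steps (1, 2, 4, 5, 6, 7, 12, 13, 14, from 2-methoxy-5-methylphenol).

Steps most likely to fail:

1. Step 12 (fragment union). The primary radical may be lost to dimerisation or hydrogen abstraction, the alkenyl iodide to hydrodeiodination or homocoupling, and the two lipophilic partners may dissolve poorly in the electrolyte. Reversible 3-exo closure of the homoallylic radical onto the unit-4 olefin may also erode its E geometry. The fallback is a two-electron coupling that forms the same bond without a radical; it sets out from alcohol 9 and returns at 25. Oxidation of 9 with MnO2 in CH2Cl2 should give the aryl tetraenal F1. Wittig methylenation (Ph3PCH3Br, KOt-Bu, THF) should give the terminal (E)-1,3-diene, the aryl pentaene F2. 9-BBN in THF should add only to the monosubstituted vinyl end and give the alkylborane F3. F3 is not isolated but coupled with iodide 23 under Suzuki–Miyaura conditions (PdCl2(dppf), AsPh3, Cs2CO3, DMF/THF/H2O, rt) to give 25.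

2. Step 5 (terminal allylic oxidation). Competing oxidation at internal allylic methylenes and over-oxidation to the enal may leave little of the terminal alcohol. The fallback replaces the ene oxidation by an epoxide/sigmatropic sequence; it sets out from 8 and returns at acid 11, so steps 6 and 7 are bypassed as well. NBS in THF/H2O at 0 °C should give the terminal bromohydrin F4 (racemic). K2CO3 in MeOH should close it to the terminal epoxide F5 (racemic). Al(Oi-Pr)3 in refluxing toluene should isomerise the epoxide to the isopropenyl carbinol F6 (racemic). Johnson–Claisen rearrangement (triethyl orthoacetate, propionic acid cat., 140 °C) through a chair transition state should give the (4E)-ethyl ester F7, in which the carbinol stereocentre is gone. Saponification with LiOH in THF/MeOH/H2O then gives 11.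

3. Step 7 (two-carbon extension). The sparingly soluble dilithioacetate may act as a base, causing 1,4-elimination of HBr from 10, or may alkylate incompletely. The fallback uses a stabilised enolate followed by dealkoxycarbonylation; it sets out from bromide 10 and returns at acid 11. NaH and dimethyl malonate in THF should give the allylated malonate F8. Krapcho dealkoxycarbonylation (LiCl, wet DMSO, 150 °C) should give the methyl ester F9. LiOH in THF/MeOH/H2O then gives 11.

**Further compounds**

F1 | step 12 | (2E,6E,10E,14E)-16-[3-methoxy-2-(methoxymethoxy)-6-methylphenyl]-2,6,10,14-tetramethylhexadeca-2,6,10,14-tetraenal | COCOc1c(OC)ccc(C)c1C/C=C(\C)CC/C=C(\C)CC/C=C(\C)CC/C=C(\C)C=O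
F2 | step 12 | 1-methoxy-2-(methoxymethoxy)-4-methyl-3-[(2E,6E,10E,14E)-3,7,11,15-tetramethylheptadeca-2,6,10,14,16-pentaenyl]benzene | COCOc1c(OC)ccc(C)c1C/C=C(\C)CC/C=C(\C)CC/C=C(\C)CC/C=C(\C)C=C
F3 | step 12 | 9-[(3E,7E,11E,15E)-17-[3-methoxy-2-(methoxymethoxy)-6-methylphenyl]-3,7,11,15-tetramethylheptadeca-3,7,11,15-tetraenyl]-9-borabicyclo[3.3.1]nonane | COCOc1c(OC)ccc(C)c1C/C=C(\C)CC/C=C(\C)CC/C=C(\C)CC/C=C(\C)CCB1C2CCCC1CCC2
F4 | step 5 | (6E,10E,14E)-3-bromo-16-[3-methoxy-2-(methoxymethoxy)-6-methylphenyl]-2,6,10,14-tetramethylhexadeca-6,10,14-trien-2-ol (racemic) | COCOc1c(OC)ccc(C)c1C/C=C(\C)CC/C=C(\C)CC/C=C(\C)CCC(Br)C(C)(C)O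
F5 | step 5 | 3-[(3E,7E,11E)-13-[3-methoxy-2-(methoxymethoxy)-6-methylphenyl]-3,7,11-trimethyltrideca-3,7,11-trienyl]-2,2-dimethyloxirane (racemic) | COCOc1c(OC)ccc(C)c1C/C=C(\C)CC/C=C(\C)CC/C=C(\C)CCC1OC1(C)C
F6 | step 5 | (6E,10E,14E)-16-[3-methoxy-2-(methoxymethoxy)-6-methylphenyl]-2,6,10,14-tetramethylhexadeca-1,6,10,14-tetraen-3-ol (racemic) | COCOc1c(OC)ccc(C)c1C/C=C(\C)CC/C=C(\C)CC/C=C(\C)CCC(O)C(C)=C
F7 | step 5 | ethyl (4E,8E,12E,16E)-18-[3-methoxy-2-(methoxymethoxy)-6-methylphenyl]-4,8,12,16-tetramethyloctadeca-4,8,12,16-tetraenoate | COCOc1c(OC)ccc(C)c1C/C=C(\C)CC/C=C(\C)CC/C=C(\C)CC/C=C(\C)CCC(=O)OCC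
F8 | step 7 | dimethyl 2-[(2E,6E,10E,14E)-16-[3-methoxy-2-(methoxymethoxy)-6-methylphenyl]-2,6,10,14-tetramethylhexadeca-2,6,10,14-tetraenyl]propanedioate | COCOc1c(OC)ccc(C)c1C/C=C(\C)CC/C=C(\C)CC/C=C(\C)CC/C=C(\C)CC(C(=O)OC)C(=O)OC
F9 | step 7 | methyl (4E,8E,12E,16E)-18-[3-methoxy-2-(methoxymethoxy)-6-methylphenyl]-4,8,12,16-tetramethyloctadeca-4,8,12,16-tetraenoate | COCOc1c(OC)ccc(C)c1C/C=C(\C)CC/C=C(\C)CC/C=C(\C)CC/C=C(\C)CCC(=O)OC
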